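**Straight line.** If target in the grey run climbs along a straight line, one steady rate is feeding it, and two readings give that rate. Between 20.0 s and 80.0 s the line reads 0.237 mM s⁻¹: this is the feed F, the target formed per litre per second. Run back, the grey line meets zero at a lag of 6.74 s.

common to all: free catalyst 10 mM
- grey: solid substrate 0.075 M; temperature 0 °C; run made earlier
- eta: solid substrate 0.050 M; at 0 °C until 2.0 min, from then on at 20 °C; time 4.0 min
- beta: solid substrate 0.050 M; at 0 °C throughout; time 1.0 min

- grey (time / s: target / %): 10.0: 1.3; 12.0: 2.1; 20.0: 4.2; 30.0: 6.0; 40.0: 11.0; 60.0: 17.4; 80.0: 23.2

(scatter of a reading: 0.5 percentage points)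

- solid, in amounts per volume of the solution: solid substrate
- at the start none of the solid substrate is in solution
- what has only dissolved of solid substrate counts as not reacted
- the earlier runs do not show what temperature does; that part of a forecast is a guess

- the winner by amount of target, in percent of the solid substrate charged; "neither" if no more than 2 percentage points parts them (eta / beta / neither)
- how much target is there at the end, in percent of the solid substrate charged: eta
- how much target is there at the end, in percent of the solid substrate charged: beta

**Solid balance.** The last grey reading holds 17.4 mM of target, more than the 10 mM of free catalyst charged, so the free catalyst turns over and the balance belongs to the solid substrate, the limiting reagent. What remains is reckoned as the charge minus F times time, so at the cold feed the estimated life of a charge is τ = charge/F, here 3.51 min. That is longer than beta's 1.0 min and shorter than eta's 4.0 min.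

**The bracket.** For beta, F running through the whole minute gives 28.5% from above. A feed that scales with the charge, after the lag, gives 16.9% from below. A constant F after the lag tightens this to 25.3%, the value held here. For eta, the charge caps target at 100%, and what F has made by the change at 2.0 min gives 53.8% from below, provided target survives; the effect of warming is a guess.

**The forecast.** It named eta the winner, with 95% for eta and 24% for beta, holding that “the absolute rate should not depend on the solid charged”. Both values lie inside the brackets.

**The result.** Eta ends with 78.9% of target and beta with 26.4%, so the winner is eta; both values lie inside the brackets, and eta ends 16 percentage points below the forecast.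

    target → over-reaction product (k = 1.50 × 10⁻⁴ s⁻¹, Ea = 89.0 kJ mol⁻¹)
    starting material + free catalyst → catalyst intermediate A (k = 10.0 L mol⁻¹ s⁻¹, Ea = 45.0 kJ mol⁻¹)
    catalyst intermediate B → free catalyst + target (k = 42.0 s⁻¹, Ea = 47.0 kJ mol⁻¹)
    solid substrate ⇌ starting material, rate k4*(cs4 - [starting material]) while solid is left; crystals form when [starting material] > cs4 (solubility = 8.10 mM, k = 0.0450 s⁻¹)
    catalyst intermediate A → catalyst intermediate B (k = 5.30 s⁻¹, Ea = 64.0 kJ mol⁻¹)
    (constants at 0 °C)

**The flask.** At 2.00 min eta held 56.2% target, 38.2% solid substrate and 0.479% over-reaction product. By 4.00 min its solid substrate stood at 0% and its over-reaction product at 21.1%. A neighbour of eta with 0.12 M of solid substrate has τ = 8.44 min, longer than its 4.0 min, and it ended with 42% of its charge still there, solid or dissolved.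

The data are calculated for substances that don't exist; scatter was added.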